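**Strategy**

The two hindered aryl–C(sp3) bonds that sit between the phenol oxygens (C7–ring B, C20–ring A) are disconnected to C–O bonds. A double aromatic Claisen ring expansion of an 18-membered bis(allyl aryl ether) forges both bonds, enlarges the ring to the 22-membered [7.7]paracyclophane, and relays two C–O stereocentres (C5, C18) to the remote benzylic centres C7 and C20, each independently, as the non-C2 array in the SMILES demands. The precursor is a macrocyclic diether in which one resorcinol oxygen of each ring is the tether atom; it is assembled from one common aldehyde and two alkynes by two Mitsunobu etherifications.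

Key step: step 14

**Remarks and assumptions**

- Structure: the SMILES as written is (1R,2S,7S,14R,15S,20S). The CIP order at C20 (dichlorobutyl > ring chain) is the reverse of that at C7 (ring chain > butyl), so the two side-chain carbons have locally opposite spatial sense. The route sets them independently to match the SMILES as given.
- Numbering used for all intermediates: ring A carries C1 and, in the target, C20; ring B carries C14 and C7. Arm A = C1(O)–C2(Me)–C3–C4–C5–C6–C7(n-Bu). Arm B = C14(O)–C15(Me)–C16–C17–C18–C19–C20(4,4-dichlorobutyl).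
- Abbreviations: TBS = tert-butyldimethylsilyl, Piv = pivaloyl, MIB = 3-exo-morpholinoisoborneol, NBSH = 2-nitrobenzenesulfonyl hydrazide.
- Rotamers of 25–28 that differ only in the placement of OAc and OPiv on a ring converge when both esters are removed in step 17.
- Catalyst and ligand antipodes are assigned from the usual facial models and are marked "expected".

**Route**

Step 1
Reactants: 1 3,5-dihydroxybenzaldehyde
Product: 2 3-formyl-5-hydroxyphenyl pivalate
Conditions: PivCl (0.95 equiv, slow addition), Et3N, THF, 0 °C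
Reagents that add atoms: pivaloyl chloride, CC(C)(C)C(Cl)=O
Why: Statistical mono-O-acylation of a symmetric diphenol (phenol acylation); the mono-ester should be separable from bis-ester and recovered 1, which are recycled, and the pivalate stays to the end as a small, electron-withdrawing O-substituent.

Step 2
Reactants: 2 3-formyl-5-hydroxyphenyl pivalate
Product: 3 3-(TBSO)-5-formylphenyl pivalate
Conditions: TBSCl, imidazole, DMF, rt
Reagents that add atoms: tert-butyldimethylsilyl chloride, CC(C)(C)[Si](C)(C)Cl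
Why: Standard phenol silylation gives a temporary aryl silyl ether that can later be removed in the presence of the alkyl TBS ethers and the pivalate.

Step 3
Reactants: 3 3-(TBSO)-5-formylphenyl pivalate; 4 (Z)-crotylboronic acid pinacol ester
Product: 5 3-(TBSO)-5-[(1R,2S)-1-hydroxy-2-methylbut-3-en-1-yl]phenyl pivalate
Conditions: (R)-TRIP (5 mol %, expected antipode), 4 Å MS, toluene, −30 °C; aqueous work-up
Reagents that add atoms: none
Why: Chiral phosphoric acid-catalysed crotylboration through a closed chair transition state, in which the (Z)-crotyl geometry gives the syn C1/C2 relationship and the catalyst directs Re-face addition, so that C1 is R and C2 is S.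

Step 4
Reactants: 5 3-(TBSO)-5-[(1R,2S)-1-hydroxy-2-methylbut-3-en-1-yl]phenyl pivalate
Product: 6 3-(TBSO)-5-[(1R,2S)-1-(TBSO)-2-methylbut-3-en-1-yl]phenyl pivalate
Conditions: TBSOTf, 2,6-lutidine, CH2Cl2, −78 → 0 °C
Reagents that add atoms: tert-butyldimethylsilyl triflate, CC(C)(C)[Si](C)(C)OS(=O)(=O)C(F)(F)F
Why: Silyl triflate silylation of the hindered benzylic alcohol; the bulky C1–OTBS group also serves later as the steric buttress next to the unwanted ortho carbon.

Step 5
Reactants: 6 3-(TBSO)-5-[(1R,2S)-1-(TBSO)-2-methylbut-3-en-1-yl]phenyl pivalate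
Product: 7 3-(TBSO)-5-[(1R,2S)-1-(TBSO)-2-methyl-5-oxopentyl]phenyl pivalate (common aldehyde)
Conditions: Rh(acac)(CO)2 (1 mol %), BIPHEPHOS (2 mol %), CO/H2 (1:1, 5 bar), toluene, 60 °C
Reagents that add atoms: carbon monoxide, [C-]#[O+]
Why: Linear-selective Rh-catalysed hydroformylation of a terminal alkene whose allylic branch disfavours the iso-aldehyde, adding C5 in one step without touching C1 or C2.

Step 6
Reactants: 7 3-(TBSO)-5-[(1R,2S)-1-(TBSO)-2-methyl-5-oxopentyl]phenyl pivalate; 8 1-hexyne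
Product: 11 3-(TBSO)-5-[(1R,2S,5S,6E)-1-(TBSO)-5-hydroxy-2-methylundec-6-en-1-yl]phenyl pivalate (arm-A allylic alcohol), via (E)-hex-1-enyl(dicyclohexyl)borane 9 (not isolated), via (E)-hex-1-enyl(methyl)zinc 10 (not isolated)
Conditions: cyclohexene, BH3·SMe2, hexanes, 0 °C; 8, toluene, 0 °C → rt; Me2Zn, −78 °C; (+)-MIB (5 mol %, expected antipode); 7, −10 °C; aq NH4Cl
Reagents that add atoms: none
Why: Syn hydroboration fixes the (E)-alkene, boron-to-zinc transmetalation gives the alkenylzinc, and amino-alcohol-catalysed enantioselective alkenylzinc addition to the aldehyde sets C5 as S by ligand control (Re face), the resident C1/C2 centres being too remote to interfere.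

Step 7
Reactants: 7 3-(TBSO)-5-[(1R,2S)-1-(TBSO)-2-methyl-5-oxopentyl]phenyl pivalate
Product: 12 3-hydroxy-5-[(1R,2S)-1-(TBSO)-2-methyl-5-oxopentyl]phenyl pivalate (ring-B phenol aldehyde)
Conditions: TBAF (1.05 equiv), AcOH (1.1 equiv), THF, 0 °C
Reagents that add atoms: none
Why: Buffered fluoride desilylation is selective for the aryl silyl ether (phenoxide leaving group) over the hindered secondary alkyl TBS ether, and the acetic acid buffer protects the enolisable aldehyde and the pivalate.

Step 8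
Reactants: 11 arm-A allylic alcohol (1R,2S,5S,6E); 12 ring-B phenol aldehyde
Product: 13 open-chain aryl ether aldehyde: ring-B oxygen on C5 of arm A (1R,2S,5R,6E); arm B (14R,15S) ending in the C18 aldehyde; ring-A OTBS
Conditions: PPh3, DIAD, toluene, 0 °C → rt
Reagents that add atoms: none
Why: Mitsunobu etherification of an acidic phenol (meta-acyloxy) with a secondary allylic alcohol proceeds by SN2 with inversion, converting (5S)-OH into the (5R)-aryl ether required for C7.

Step 9
Reactants: 14 hex-5-yn-1-ol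
Product: 15 hex-5-ynal
Conditions: Dess–Martin periodinane, CH2Cl2, 0 °C → rt
Reagents that add atoms: none
Why: Dess–Martin oxidation of a primary alcohol stops at the aldehyde and leaves the terminal alkyne untouched.

Step 10
Reactants: 15 hex-5-ynal
Product: 16 6,6-dichlorohex-1-yne
Conditions: Ph3PO (15 mol %), (COCl)2 (1.3 equiv), CHCl3, rt (slow addition of 15)
Reagents that add atoms: oxalyl chloride, O=C(Cl)C(Cl)=O
Why: Phosphine oxide-catalysed deoxydichlorination (Appel-type P(V) catalysis via a chlorophosphonium salt) converts the aldehyde into the gem-dichloride early, so that no chlorination is needed on the macrocycle.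

Step 11
Reactants: 13 open-chain aryl ether aldehyde; 16 6,6-dichlorohex-1-yne
Product: 19 open-chain aryl ether with the arm-B allylic alcohol (18R,19E) carrying the 4,4-dichlorobutyl group on C20; ring-A OTBS, via (E)-(6,6-dichlorohex-1-enyl)dicyclohexylborane 17 (not isolated), via (E)-(6,6-dichlorohex-1-enyl)(methyl)zinc 18 (not isolated)
Conditions: cyclohexene, BH3·SMe2, hexanes, 0 °C; 16, toluene, 0 °C → rt; Me2Zn, −78 °C; (−)-MIB (5 mol %, expected antipode); 13, −10 °C; aq NH4Cl
Reagents that add atoms: none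
Why: The same hydroboration/transmetalation/enantioselective alkenylzinc addition as in step 6, run with the enantiomeric ligand (Si face) to set C18 as R, opposite in sense to C5 as the target requires; the gem-dichloride and the allyl aryl ether are inert to the zinc reagent.

Step 12
Reactants: 19 open-chain aryl ether with the arm-B allylic alcohol
Product: 20 seco phenol alcohol (ring-A OH free; (18R)-allylic OH free)
Conditions: TBAF (1.05 equiv), AcOH (1.1 equiv), THF, 0 °C
Reagents that add atoms: none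
Why: Buffered fluoride desilylation again removes only the aryl TBS ether, unmasking the single phenol needed for ring closure.

Step 13
Reactants: 20 seco phenol alcohol
Product: 21 18-membered bis(allyl aryl ether) macrocycle (1R,2S,5R,14R,15S,18S; both side-chain alkenes E)
Conditions: PPh3 (5 equiv), DIAD (5 equiv), toluene, 0.001 M, syringe-pump addition of 20, 0 °C → rt
Reagents that add atoms: none
Why: Intramolecular Mitsunobu etherification under high dilution closes the ring at a C–O bond with SN2 inversion, (18R)-OH to (18S)-ether, which is kinetically much easier than closing the hindered C–aryl bond directly.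

Step 14
Reactants: 21 18-membered bis(allyl aryl ether) macrocycle
Product: 25 [7.7]paracyclophane-5,18-diene diacetate dipivalate bis-TBS ether (1R,2S,5E,7S,14R,15S,18E,20R), via mono-rearranged phenol (butyl arm) 22 (not isolated), via mono-rearranged phenol (dichlorobutyl arm) 23 (not isolated), via bis-phenol paracyclophanediene 24 (not isolated)
Conditions: N,N-diethylaniline (0.01 M, degassed), 175 °C, sealed vessel; then rt, Ac2O, DMAP
Reagents that add atoms: acetic anhydride, CC(=O)OC(C)=O
Why: Two concerted suprafacial [3,3] shifts, each through a chair transition state followed by tautomerisation of the ortho-dienone; the closest known reaction is the thermal aromatic Claisen rearrangement of enantioenriched (E)-1,3-disubstituted allyl aryl ethers with 1,3-chirality transfer. No ring is closed end to end: because each migrating allyl unit has its carbinol carbon in the ring and its distal alkene carbon outside, each shift is a two-atom sigmatropic ring expansion (18 → 20 → 22) that trades a ring C–O bond for the C7–ring B or C20–ring A bond. C7 and C20 are set by transfer from C5 and C18: with the ring CH2 (C4 or C17) pseudo-equatorial the new C5=C6 and C18=C19 alkenes are E and the arene is delivered to the face from which oxygen leaves, so (5R) gives (7S) and (18S) gives (20R), the latter becoming 20S by CIP once the alkene is saturated. The step needs the ortho carbon between the two oxygens and not the one beside C1/C14; this should be secured by the α-branched silyloxyalkyl substituent, which buttresses the competing site, and by the meta-acyloxy group, which as an inductively withdrawing meta substituent should bias the shift toward its own neighbour. Acetylation in the same flask caps the new phenols, removing the O–H that an abnormal Claisen (enolene) pathway or later oxidation would need.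

Step 15
Reactants: 25 paracyclophanediene diacetate dipivalate bis-TBS ether
Product: 26 saturated [7.7]paracyclophane diacetate dipivalate bis-TBS ether (1R,2S,7S,14R,15S,20S)
Conditions: NBSH (excess, portions), Et3N, CH2Cl2, rt
Reagents that add atoms: none
Why: Diimide reduction transfers H2 in a concerted syn fashion without a metal hydride, so the alkenes cannot migrate into conjugation and scramble the allylic-benzylic C7/C20 centres, and neither C–Cl nor benzylic C–O bonds are hydrogenolysed.

Step 16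
Reactants: 26 saturated paracyclophane diacetate dipivalate bis-TBS ether
Product: 27 paracyclophane-1,14-diol diacetate dipivalate (1R,2S,7S,14R,15S,20S)
Conditions: HF·pyridine, pyridine, THF, 0 °C → rt
Reagents that add atoms: none
Why: Acidic fluoride desilylation cleaves the two secondary alkyl TBS ethers while the aryl esters and the gem-dichloride are stable, and the meta-acyloxy arenes disfavour benzylic ionisation.

Step 17
Reactants: 27 paracyclophane-1,14-diol diacetate dipivalate
Product: 29 CNP0135078.1 (1R,2S,7S,14R,15S,20S), via bis(N-trichloroacetylcarbamate) 28 (not isolated)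
Conditions: Cl3CC(O)NCO, CH2Cl2, 0 °C; then K2CO3, MeOH, rt → 40 °C, argon
Reagents that add atoms: trichloroacetyl isocyanate, O=C=NC(=O)C(Cl)(Cl)Cl
Why: Carbamoylation with trichloroacetyl isocyanate followed by basic methanolysis, which removes the trichloroacetyl groups and all four aryl esters (phenoxide leaving groups) in the same flask, while the primary alkyl carbamates (alkoxide leaving group) and the gem-dichloride should survive.

**Compound list**

1 | 3,5-dihydroxybenzaldehyde | O=Cc1cc(O)cc(O)c1 | starting material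
2 | 3-formyl-5-hydroxyphenyl pivalate | CC(C)(C)C(=O)Oc1cc(O)cc(C=O)c1 | intermediate
3 | 3-(TBSO)-5-formylphenyl pivalate | CC(C)(C)C(=O)Oc1cc(O[Si](C)(C)C(C)(C)C)cc(C=O)c1 | intermediate
4 | (Z)-crotylboronic acid pinacol ester | C/C=C\CB1OC(C)(C)C(C)(C)O1 | starting material
5 | 3-(TBSO)-5-[(1R,2S)-1-hydroxy-2-methylbut-3-en-1-yl]phenyl pivalate | C=C[C@H](C)[C@@H](O)c1cc(O[Si](C)(C)C(C)(C)C)cc(OC(=O)C(C)(C)C)c1 | intermediate
6 | 3-(TBSO)-5-[(1R,2S)-1-(TBSO)-2-methylbut-3-en-1-yl]phenyl pivalate | C=C[C@H](C)[C@@H](O[Si](C)(C)C(C)(C)C)c1cc(O[Si](C)(C)C(C)(C)C)cc(OC(=O)C(C)(C)C)c1 | intermediate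
7 | 3-(TBSO)-5-[(1R,2S)-1-(TBSO)-2-methyl-5-oxopentyl]phenyl pivalate (common aldehyde) | O=CCC[C@H](C)[C@@H](O[Si](C)(C)C(C)(C)C)c1cc(O[Si](C)(C)C(C)(C)C)cc(OC(=O)C(C)(C)C)c1 | intermediate
8 | 1-hexyne | CCCCC#C | starting material
9 | (E)-hex-1-enyl(dicyclohexyl)borane | CCCC/C=C/B(C1CCCCC1)C1CCCCC1 | intermediate
10 | (E)-hex-1-enyl(methyl)zinc | CCCC/C=C/[Zn]C | intermediate
11 | 3-(TBSO)-5-[(1R,2S,5S,6E)-1-(TBSO)-5-hydroxy-2-methylundec-6-en-1-yl]phenyl pivalate (arm-A allylic alcohol) | CCCC/C=C/[C@@H](O)CC[C@H](C)[C@@H](O[Si](C)(C)C(C)(C)C)c1cc(O[Si](C)(C)C(C)(C)C)cc(OC(=O)C(C)(C)C)c1 | intermediate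
12 | 3-hydroxy-5-[(1R,2S)-1-(TBSO)-2-methyl-5-oxopentyl]phenyl pivalate (ring-B phenol aldehyde) | O=CCC[C@H](C)[C@@H](O[Si](C)(C)C(C)(C)C)c1cc(O)cc(OC(=O)C(C)(C)C)c1 | intermediate
13 | open-chain aryl ether aldehyde (1R,2S,5R,6E,14R,15S); ring-B O on C5; C18 aldehyde; ring-A OTBS | CCCC/C=C/[C@H](Oc1cc(OC(=O)C(C)(C)C)cc(c1)[C@H](O[Si](C)(C)C(C)(C)C)[C@@H](C)CCC=O)CC[C@H](C)[C@@H](O[Si](C)(C)C(C)(C)C)c1cc(O[Si](C)(C)C(C)(C)C)cc(OC(=O)C(C)(C)C)c1 | intermediate
14 | hex-5-yn-1-ol | C#CCCCCO | starting material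
15 | hex-5-ynal | C#CCCCC=O | intermediate
16 | 6,6-dichlorohex-1-yne | C#CCCCC(Cl)Cl | intermediate
17 | (E)-(6,6-dichlorohex-1-enyl)dicyclohexylborane | ClC(Cl)CCC/C=C/B(C1CCCCC1)C1CCCCC1 | intermediate
18 | (E)-(6,6-dichlorohex-1-enyl)(methyl)zinc | ClC(Cl)CCC/C=C/[Zn]C | intermediate
19 | open-chain aryl ether with arm-B allylic alcohol (1R,2S,5R,6E,14R,15S,18R,19E); ring-A OTBS | CCCC/C=C/[C@H](Oc1cc(OC(=O)C(C)(C)C)cc(c1)[C@H](O[Si](C)(C)C(C)(C)C)[C@@H](C)CC[C@@H](O)/C=C/CCCC(Cl)Cl)CC[C@H](C)[C@@H](O[Si](C)(C)C(C)(C)C)c1cc(O[Si](C)(C)C(C)(C)C)cc(OC(=O)C(C)(C)C)c1 | intermediate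
20 | seco phenol alcohol (ring-A OH and (18R)-OH free) | CCCC/C=C/[C@H](Oc1cc(OC(=O)C(C)(C)C)cc(c1)[C@H](O[Si](C)(C)C(C)(C)C)[C@@H](C)CC[C@@H](O)/C=C/CCCC(Cl)Cl)CC[C@H](C)[C@@H](O[Si](C)(C)C(C)(C)C)c1cc(O)cc(OC(=O)C(C)(C)C)c1 | intermediate
21 | 18-membered bis(allyl aryl ether) macrocycle (1R,2S,5R,14R,15S,18S) | CCCC/C=C/[C@H]1CC[C@H](C)[C@@H](O[Si](C)(C)C(C)(C)C)c2cc(OC(=O)C(C)(C)C)cc(c2)O[C@H](/C=C/CCCC(Cl)Cl)CC[C@H](C)[C@@H](O[Si](C)(C)C(C)(C)C)c2cc(OC(=O)C(C)(C)C)cc(c2)O1 | intermediate
22 | 20-membered mono-rearranged phenol, butyl arm shifted (7S; 18S ether remains) | CCCC[C@H]1/C=C/CC[C@H](C)[C@@H](O[Si](C)(C)C(C)(C)C)c2cc(OC(=O)C(C)(C)C)cc(c2)O[C@H](/C=C/CCCC(Cl)Cl)CC[C@H](C)[C@@H](O[Si](C)(C)C(C)(C)C)c2cc(O)c1c(OC(=O)C(C)(C)C)c2 | intermediate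
23 | 20-membered mono-rearranged phenol, dichlorobutyl arm shifted (20R; 5R ether remains) | CCCC/C=C/[C@H]1CC[C@H](C)[C@@H](O[Si](C)(C)C(C)(C)C)c2cc(O)c(c(OC(=O)C(C)(C)C)c2)[C@H](CCCC(Cl)Cl)/C=C/CC[C@H](C)[C@@H](O[Si](C)(C)C(C)(C)C)c2cc(OC(=O)C(C)(C)C)cc(c2)O1 | intermediate
24 | [7.7]paracyclophane-5,18-diene bis-phenol dipivalate bis-TBS ether (1R,2S,5E,7S,14R,15S,18E,20R) | CCCC[C@H]1/C=C/CC[C@H](C)[C@@H](O[Si](C)(C)C(C)(C)C)c2cc(O)c(c(OC(=O)C(C)(C)C)c2)[C@H](CCCC(Cl)Cl)/C=C/CC[C@H](C)[C@@H](O[Si](C)(C)C(C)(C)C)c2cc(O)c1c(OC(=O)C(C)(C)C)c2 | intermediate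
25 | [7.7]paracyclophane-5,18-diene diacetate dipivalate bis-TBS ether (1R,2S,5E,7S,14R,15S,18E,20R) | CCCC[C@H]1/C=C/CC[C@H](C)[C@@H](O[Si](C)(C)C(C)(C)C)c2cc(OC(C)=O)c(c(OC(=O)C(C)(C)C)c2)[C@H](CCCC(Cl)Cl)/C=C/CC[C@H](C)[C@@H](O[Si](C)(C)C(C)(C)C)c2cc(OC(C)=O)c1c(OC(=O)C(C)(C)C)c2 | intermediate
26 | saturated [7.7]paracyclophane diacetate dipivalate bis-TBS ether (1R,2S,7S,14R,15S,20S) | CCCC[C@H]1CCCC[C@H](C)[C@@H](O[Si](C)(C)C(C)(C)C)c2cc(OC(C)=O)c(c(OC(=O)C(C)(C)C)c2)[C@H](CCCC(Cl)Cl)CCCC[C@H](C)[C@@H](O[Si](C)(C)C(C)(C)C)c2cc(OC(C)=O)c1c(OC(=O)C(C)(C)C)c2 | intermediate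
27 | [7.7]paracyclophane-1,14-diol diacetate dipivalate (1R,2S,7S,14R,15S,20S) | CCCC[C@H]1CCCC[C@H](C)[C@@H](O)c2cc(OC(C)=O)c(c(OC(=O)C(C)(C)C)c2)[C@H](CCCC(Cl)Cl)CCCC[C@H](C)[C@@H](O)c2cc(OC(C)=O)c1c(OC(=O)C(C)(C)C)c2 | intermediate
28 | 1,14-bis(N-trichloroacetylcarbamate) diacetate dipivalate | CCCC[C@H]1CCCC[C@H](C)[C@@H](OC(=O)NC(=O)C(Cl)(Cl)Cl)c2cc(OC(C)=O)c(c(OC(=O)C(C)(C)C)c2)[C@H](CCCC(Cl)Cl)CCCC[C@H](C)[C@@H](OC(=O)NC(=O)C(Cl)(Cl)Cl)c2cc(OC(C)=O)c1c(OC(=O)C(C)(C)C)c2 | intermediate
29 | CNP0135078.1 (1R,2S,7S,14R,15S,20S) | CCCC[C@H]1CCCC[C@H](C)[C@@H](OC(N)=O)c2cc(O)c(c(O)c2)[C@H](CCCC(Cl)Cl)CCCC[C@H](C)[C@@H](OC(N)=O)c2cc(O)c1c(O)c2 | target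

**Summary**

Total step count: 17. Longest linear sequence: 14 steps (steps 1–6, 8, 11–17).

**Steps most likely to fail**

1. Step 14. What may go wrong: migration of an allyl unit to the ortho carbon beside the benzylic branch, leakage through the axial or boat transition state (Z-alkene, wrong C7 or C20), or thermal ionisation and elimination of the secondary allylic ethers; each fault compounds over two events in one flask. Fallback (staged ring expansion, sets out from 20, returns at 25): 20 is heated alone (N,N-diethylaniline, 165 °C) so that the arm-A ether rearranges in the open chain, where this shift can be optimised by itself and a wrong-ortho or Z isomer removed by chromatography, giving the open-chain C7-arylated phenol F1. Mitsunobu macro-etherification of F1 under high dilution should then give 22 as an isolated compound, because only the unhindered ring-A phenol can reach C18 in an unstrained (20-membered) ring. A single Claisen ring expansion of 22 (N,N-diethylaniline, 175 °C) gives 24, which is acetylated (Ac2O, DMAP) to 25.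

2. Step 13. What may go wrong: intermolecular etherification to oligomers, and SN2′ or elimination collapse of the allylic oxyphosphonium ion with loss of the C18 configuration. Fallback (ring closure at the alkyne stage, sets out from 13 and 16, returns at 21): zinc-ProPhenol-catalysed alkynylation of 13 with 16 (Me2Zn, ProPhenol ligand chosen for Si-face addition, Ph3PO, toluene, 0 °C) gives the (18R)-propargylic alcohol F2. Mesylation (MsCl, Et3N, CH2Cl2, −20 °C) gives the propargylic mesylate F3. CsF in DMF under high dilution unmasks the ring-A phenoxide, which closes the 18-membered ring by Williamson-type SN2 with inversion (no allylic SN2′ or diene channel is open at the alkyne) to the macrocyclic propargyl aryl ether F4. Ru-catalysed trans-hydrosilylation ([Cp*Ru(MeCN)3]PF6, (EtO)3SiH, CH2Cl2) gives the (Z)-vinylsilane F5, and protodesilylation (AgF, THF/MeOH/H2O) gives 21 with the (E)-alkene.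

3. Step 6 (and in the same way step 11). What may go wrong: poor facial control in the alkenylzinc addition to an unbranched, enolisable aldehyde, with competing methyl transfer or aldolisation. Fallback (reagent-controlled ketone reduction, sets out from 7 and 8, returns at 11): the same alkenylzinc addition run without ligand gives 11 mixed with its C5 epimer, the (5R)-alcohol F6. Dess–Martin oxidation of the mixture gives the (E)-enone F7. Corey–Bakshi–Shibata reduction ((R)-Me-CBS expected, catecholborane, toluene, −78 °C) returns 11; the same detour can serve arm B.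

**Further compounds**

F1 | step 14 | open-chain C7-arylated phenol (arm A rearranged onto ring B; ring-A OH and (18R)-allylic OH free; 1R,2S,5E,7S,14R,15S,18R,19E) | CCCC[C@@H](/C=C/CC[C@H](C)[C@@H](O[Si](C)(C)C(C)(C)C)c1cc(O)cc(OC(=O)C(C)(C)C)c1)c1c(O)cc(cc1OC(=O)C(C)(C)C)[C@H](O[Si](C)(C)C(C)(C)C)[C@@H](C)CC[C@@H](O)/C=C/CCCC(Cl)Cl
F2 | step 13 | (18R)-propargylic alcohol analogue of 19 | CCCC/C=C/[C@H](Oc1cc(OC(=O)C(C)(C)C)cc(c1)[C@H](O[Si](C)(C)C(C)(C)C)[C@@H](C)CC[C@@H](O)C#CCCCC(Cl)Cl)CC[C@H](C)[C@@H](O[Si](C)(C)C(C)(C)C)c1cc(O[Si](C)(C)C(C)(C)C)cc(OC(=O)C(C)(C)C)c1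
F3 | step 13 | (18R)-propargylic methanesulfonate of F2 | CCCC/C=C/[C@H](Oc1cc(OC(=O)C(C)(C)C)cc(c1)[C@H](O[Si](C)(C)C(C)(C)C)[C@@H](C)CC[C@@H](OS(C)(=O)=O)C#CCCCC(Cl)Cl)CC[C@H](C)[C@@H](O[Si](C)(C)C(C)(C)C)c1cc(O[Si](C)(C)C(C)(C)C)cc(OC(=O)C(C)(C)C)c1
F4 | step 13 | 18-membered macrocycle with (5R)-allyl and (18S)-propargyl aryl ethers | CCCC/C=C/[C@H]1CC[C@H](C)[C@@H](O[Si](C)(C)C(C)(C)C)c2cc(OC(=O)C(C)(C)C)cc(c2)O[C@H](C#CCCCC(Cl)Cl)CC[C@H](C)[C@@H](O[Si](C)(C)C(C)(C)C)c2cc(OC(=O)C(C)(C)C)cc(c2)O1
F5 | step 13 | (Z)-C20-triethoxysilyl alkene from F4 | CCCC/C=C/[C@H]1CC[C@H](C)[C@@H](O[Si](C)(C)C(C)(C)C)c2cc(OC(=O)C(C)(C)C)cc(c2)O[C@H](/C=C(/CCCC(Cl)Cl)[Si](OCC)(OCC)OCC)CC[C@H](C)[C@@H](O[Si](C)(C)C(C)(C)C)c2cc(OC(=O)C(C)(C)C)cc(c2)O1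
F6 | step 6 | (5R)-epimer of 11 | CCCC/C=C/[C@H](O)CC[C@H](C)[C@@H](O[Si](C)(C)C(C)(C)C)c1cc(O[Si](C)(C)C(C)(C)C)cc(OC(=O)C(C)(C)C)c1
F7 | step 6 | (E)-enone (C5 ketone) from 11 and F6 | CCCC/C=C/C(=O)CC[C@H](C)[C@@H](O[Si](C)(C)C(C)(C)C)c1cc(O[Si](C)(C)C(C)(C)C)cc(OC(=O)C(C)(C)C)c1
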